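## Structural features

The target (C33H26O6) is a linear trimer of 8-methoxy-1-naphthol: three naphthalene units, each with a hydroxyl at C1 and a peri methoxy at C8, no sp3 carbon and no stereogenic centre. Unit A is joined through its C2 (ortho to OH) to C2 of the central unit B, and unit B is joined through its C4 (para to OH) to C4 of unit C. The molecule therefore holds one ortho–ortho and one para–para biaryl bond. The A–B axis carries only the two hydroxyls as ortho substituents and rotates freely. The B–C axis is of the 1,1′-binaphthyl type, flanked only by ortho and peri CH groups. The fragile elements are the three electron-rich free naphthols, which are easily oxidised to quinones or coupled oxidatively, above all at the open para position of unit A and the open ortho position of unit C. The aryl methyl ethers must stay distinct from the hydroxyls, so a global demethylation at the end is excluded. The real difficulty is the ordered, unsymmetrical joining of three identical monomers through two different positions, which a direct oxidative coupling cannot dictate. The key step exploits the oxygenated ring of unit C: C1 (bearing OH) is the former ester carbon of a 2-methoxybenzoate, C4 (bearing unit B) is a benzylic carbon, C4a, C8a and the C8 methoxy come with the benzoate ring, and C2–C3 are delivered by a two-carbon acrylate unit.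

## Logic of the disconnections

21 ⇒ 20. The last bonds to be cleaved are the two acetal O–CH2 bonds on the oxygens of units A and B. These hydroxyls must be masked through the strongly basic annulation and the organometallic steps, and the MOM group also serves earlier as a directing group. The gain is that 20 has one free naphthol only. The forward step must use acid mild enough to leave the four aryl methyl ethers alone, with air excluded.

20 ⇒ 19 ⇒ 18. The C2–CO2H bond of unit C and the ester C–O bond are restored. The carboxyl group is the activating group of the annulation and is removed tracelessly afterwards. This leads back to the direct annulation product. The forward steps demand saponification of a hindered, hydrogen-bonded ester and a protodecarboxylation that spares the MOM ethers.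

18 ⇒ 13 + 14. The C3–C4 and C1–C2 bonds of unit C are cut. C1 is an ester carbon and C4 a benzylic carbon of one benzoate, so a single anionic cascade can form both bonds and the aromatic ring. The gain is large: the whole phenol ring of unit C disappears and the para B–C biaryl link becomes an aryl–CH2 bond. The forward step requires selective deprotonation at the doubly benzylic carbon and conjugate (not carbonyl) addition to 14.

13 ⇒ 9 + 12, 12 ⇒ 11 ⇒ 10. The CH2–C4 bond of unit B is cut as an sp3–sp2 cross-coupling, which places the benzyl group exactly where the halogen of 9 sits. An electrophilic benzylation of a preformed symmetrical bis-naphthol was rejected: it would need a statistical mono-functionalisation, it offers a competing site para to methoxy, and the ortho-ester benzyl bromide 11 would lactonise under Lewis acid. The gain is a binaphthyl bromide and a one-step derivative of 10. The forward step demands formation of 12 without homocoupling and palladium insertion into a hindered, electron-rich C–Br bond.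

9 ⇒ 5 + 8. The C2–C2′ biaryl bond between units A and B is cut. The two halves are made different before they are joined, so the C4 handle sits on one unit only and no desymmetrisation is needed. Both halves derive from 2. The forward step must discriminate the C–I bond of 8 from its C–Br bond.

5 ⇒ 3 ⇒ 2. The C2–B bond is cut back to a C–H bond via 4, and the O–MOM bond to the free naphthol. The acetal directs the metalation to C2, so no halogen is needed on unit A. The demand is regioselective lithiation ortho to the acetal and not ortho to the methyl ether.

8 ⇒ 7 ⇒ 6 ⇒ 2. The O–MOM, C2–I and C4–Br bonds are cut in that order. The free naphthol directs electrophiles first to the para and then to the only remaining ortho position. The demand is that the first halogenation be para-selective and stop at one bromine.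

2 ⇒ 1. One O–CH3 bond is cut. The peri hydrogen bond in 2 makes the second hydroxyl much less reactive, so the forward mono-methylation should stop cleanly.

## Other disconnections considered

Alternative 1: The cut is the ortho–ortho biaryl bond between C2 of unit A and C2 of unit B.
- Forward step: the two naphthol oxygens beside that bond are first tied together by a diisopropylsilylene bridge, giving the bis(aryloxy)silane A2. In A2 unit A carries bromine at C2 and unit B, already joined through C4 to MOM-protected unit C, keeps its C2–H. Pd(OAc)2 with a bulky trialkylphosphine, Cs2CO3 and pivalic acid would insert zerovalent palladium into the C–Br bond, palladate C2 of unit B by carboxylate-assisted concerted metalation–deprotonation and, after reductive elimination, close the seven-membered dioxasilepine A1. Fluoride and acid would then free the triol.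
- In favour: the tether enforces coupling between two different naphthols and lets only the ortho C–H of unit B reach the metal. The B–C half A3 would come from the para–para oxidative dimer A4 of 2, so no ring is built from scratch.
- Against: A3 needs a statistical mono-protection of the symmetrical A4, and the formation of A4 competes with ortho–para and ortho–ortho coupling. The unsymmetrical A2 must be assembled stepwise from two hindered, hydrogen-bonded naphthols without scrambling to symmetrical silanes. The Si–O bonds must survive carbonate and pivalate above 100 °C while an electron-rich aryl bromide next to a silyloxy group adds slowly to palladium.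
- Comparison: both plans make the A–B bond with palladium and are equal in the regiochemical certainty of that bond; the alternative secures it by geometry, the chosen plan by two prefunctionalised partners (5 and 8). On step economy the alternative is the better plan, at roughly eight steps against thirteen. The chosen plan is the safer one for the B–C link, which it fixes through a benzylic carbon and an annulation instead of the site selectivity of an oxidative coupling.

Alternative 2: The cuts are the C1–C2 and C2–C3 bonds of unit A, so the phenol ring of the 2-linked terminal naphthol is built onto a B–C dimer.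
- Forward step: the naphthylmethylmagnesium chloride A7 (CH2MgCl on C2 of unit B, both hydroxyls as MOM ethers) adds to the lactone carbonyl of 8-methoxyisocoumarin A6. Collapse of the adduct opens the ring to an aryl benzyl ketone carrying an aldehyde enolate. After proton transfer the doubly activated methylene attacks the aldehyde, and loss of water gives the trimer A5 with the hydroxyl of unit A free.
- In favour: the isocoumarin brings C1, C3, C4 and the methoxy-bearing ring in the correct 1,8-relationship. No surplus carboxyl remains, so the two steps of hydrolysis and decarboxylation are saved; on this point the alternative is the better plan. A6 should be reachable from 10 in about two steps.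
- Against: A7 is an electron-rich ortho-alkoxy naphthylmethyl Grignard reagent. Its halide precursor would ionise easily and Wurtz coupling would compete with magnesium insertion. It also presupposes a B–C dimer differentiated at one ortho position and fitted with a one-carbon handle. The ring-opened ketone can be enolised by A7, which consumes reagent, and the aldehyde stays masked as its enolate until a proton source intervenes, so the aldol closure may need a separate treatment.
- Comparison: mechanistically this is the mirror image of the chosen step, with the benzoate-derived partner as electrophile instead of nucleophile. Both plans are equal in fixing the 1,8-dioxygenation pattern through a building block derived from 10. The chosen plan generates its nucleophile by deprotonating a stable diarylmethane, which is more secure than metal insertion into a labile halide. Overall step counts should be comparable, since the savings after the key step are offset by the preparation of A7.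

Alternative 3: The cut is the bond between C1 and C8a of unit A.
- Forward step: the butenoic acid A9 carries unit B on C2 and a 2-bromo-5-methoxyphenyl group on C4. Heating with acetic anhydride and sodium acetate forms the mixed anhydride and then the dienylketene. A thermal six-electron electrocyclisation that includes one aromatic double bond closes the ring, and tautomerisation and acetylation give the naphthyl acetate A8. The bromine para to the methoxy group blocks the otherwise preferred closure site and forces closure ortho to methoxy. It would be removed later by hydrogenolysis over Pd/C together with the two benzyl ethers.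
- In favour: the step needs no strong base, no organometallic reagent and no low temperature; on operational simplicity the alternative is the better plan. The acetate is orthogonal to the benzyl ethers, and the blocking bromine costs no extra deprotection step.
- Against: only one C–C bond is formed, so the whole four-carbon chain with both aryl groups must be assembled beforehand on an already differentiated B–C dimer. Ring closure is forced into the crowded position between the chain and the methoxy group. The styrene must reach the Z geometry by equilibration, and condensations of the mixed anhydride compete.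
- Comparison: here the regiochemistry is imposed by a blocking group, whereas in the chosen plan it is inherent in the substitution pattern of 10; the chosen plan is the better one on that point. Both plans are equal in ending with an aromatisation that makes ring closure irreversible. The chosen key step forms two bonds from a commercial two-carbon partner, so the alternative is expected to be longer.

Key step: step 10

Assumption: the B–C axis, of the 1,1′-binaphthyl type without further ortho substituents, is taken to equilibrate at ambient temperature, so the target is made without axial stereocontrol, in line with a structure that specifies no axial configuration.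

## Route

Step 1
Reactants: 1 naphthalene-1,8-diol
Product: 2 8-methoxynaphthalen-1-ol
Conditions: MeI (1.05 equiv), K2CO3 (1.1 equiv), acetone, 25 °C
Reagents that add atoms: iodomethane, CI
Why: Williamson ether synthesis; the hydroxyl left in 2 is locked in a peri hydrogen bond to the new methoxy group and is far less acidic, so methylation should stop at the monoether.

Step 2
Reactants: 2 8-methoxynaphthalen-1-ol
Product: 3 8-methoxy-1-(methoxymethoxy)naphthalene
Conditions: NaH (1.2 equiv), DMF, 0 °C; MOMCl (1.2 equiv), 0 °C to rt
Reagents that add atoms: chloromethyl methyl ether, COCCl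
Why: O-alkylation of the sodium naphtholate to the mixed acetal; NaH is used because the hydrogen-bonded hydroxyl reacts sluggishly with amine bases.

Step 3
Reactants: 3 8-methoxy-1-(methoxymethoxy)naphthalene
Product: 5 2-[8-methoxy-1-(methoxymethoxy)naphthalen-2-yl]-4,4,5,5-tetramethyl-1,3,2-dioxaborolane, via [8-methoxy-1-(methoxymethoxy)naphthalen-2-yl]lithium 4 (not isolated)
Conditions: n-BuLi (1.2 equiv), TMEDA, Et2O, 0 °C to rt; i-PrOBpin (1.5 equiv), −78 °C to rt; aq NH4Cl
Reagents that add atoms: 2-isopropoxy-4,4,5,5-tetramethyl-1,3,2-dioxaborolane, CC(C)OB1OC(C)(C)C(C)(C)O1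
Why: Directed ortho-metalation followed by borylation; the chelating acetal outranks the methyl ether as directing group, so lithiation should occur at C2 and not at C7, and the borate traps the aryllithium.

Step 4
Reactants: 2 8-methoxynaphthalen-1-ol
Product: 6 4-bromo-8-methoxynaphthalen-1-ol
Conditions: NBS (1.0 equiv), MeCN, −20 to 0 °C, dark
Reagents that add atoms: N-bromosuccinimide, O=C1CCC(=O)N1Br
Why: Electrophilic aromatic bromination; in a polar aprotic solvent 1-naphthols react preferentially at the para alpha position (C4), and the ring with the free hydroxyl is more activated than the methyl ether ring.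

Step 5
Reactants: 6 4-bromo-8-methoxynaphthalen-1-ol
Product: 7 4-bromo-2-iodo-8-methoxynaphthalen-1-ol
Conditions: NIS (1.05 equiv), TsOH·H2O (10 mol%), MeCN, 0 °C to rt
Reagents that add atoms: N-iodosuccinimide, O=C1CCC(=O)N1I
Why: Electrophilic aromatic iodination; with the para position blocked, C2 is the only site activated by the free hydroxyl.

Step 6
Reactants: 7 4-bromo-2-iodo-8-methoxynaphthalen-1-ol
Product: 8 4-bromo-2-iodo-8-methoxy-1-(methoxymethoxy)naphthalene
Conditions: NaH (1.2 equiv), DMF, 0 °C; MOMCl (1.3 equiv), 0 °C to rt
Reagents that add atoms: chloromethyl methyl ether, COCCl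
Why: O-alkylation of the naphtholate; the small chloromethyl ether should reach the oxygen despite the ortho iodine and the peri methoxy group, and the aryl halides are inert to NaH at this temperature.

Step 7
Reactants: 5 2-[8-methoxy-1-(methoxymethoxy)naphthalen-2-yl]-4,4,5,5-tetramethyl-1,3,2-dioxaborolane; 8 4-bromo-2-iodo-8-methoxy-1-(methoxymethoxy)naphthalene
Product: 9 4-bromo-8,8'-dimethoxy-1,1'-bis(methoxymethoxy)-2,2'-binaphthalene
Conditions: Pd(PPh3)4 (5 mol%), K3PO4 (3 equiv), 1,4-dioxane/H2O (5:1), 70 °C; 5 limited to 1.05 equiv
Reagents that add atoms: none
Why: Suzuki–Miyaura coupling; zerovalent palladium with a triarylphosphine inserts into the C–I bond much faster than into the C–Br bond, so the biaryl bond should form at C2 only and the bromine at C4 remains; the new biaryl has just two ortho substituents.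

Step 8
Reactants: 10 methyl 2-methoxy-6-methylbenzoate
Product: 11 methyl 2-(bromomethyl)-6-methoxybenzoate
Conditions: NBS (1.05 equiv), AIBN (5 mol%), PhCF3, 85 °C
Reagents that add atoms: N-bromosuccinimide, O=C1CCC(=O)N1Br
Why: Wohl–Ziegler benzylic bromination; radical conditions in a non-polar solvent favour the benzylic position over the anisole ring, and 11 is used directly to limit lactonisation on storage.

Step 9
Reactants: 11 methyl 2-(bromomethyl)-6-methoxybenzoate; 9 4-bromo-8,8'-dimethoxy-1,1'-bis(methoxymethoxy)-2,2'-binaphthalene
Product: 13 methyl 2-{[8,8'-dimethoxy-1,1'-bis(methoxymethoxy)-[2,2'-binaphthalen]-4-yl]methyl}-6-methoxybenzoate, via [3-methoxy-2-(methoxycarbonyl)benzyl]zinc bromide 12 (not isolated)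
Conditions: 11 (1.4 equiv), Zn dust (2 equiv), LiCl (1.5 equiv), THF, 0 to 25 °C; then 9, Pd(OAc)2 (2 mol%), SPhos (4 mol%), THF, 25 to 50 °C
Reagents that add atoms: none
Why: LiCl-promoted zinc insertion gives the benzylic zinc reagent 12, which tolerates its ortho ester; Negishi coupling at the single C–Br bond of 9 with an electron-rich biarylphosphine catalyst forms the diarylmethane, its position fixed by the halogen.

Step 10
Reactants: 13 methyl 2-{[8,8'-dimethoxy-1,1'-bis(methoxymethoxy)-[2,2'-binaphthalen]-4-yl]methyl}-6-methoxybenzoate; 14 methyl (E)-3-methoxyacrylate
Product: 18 methyl 1-hydroxy-8-methoxy-4-[8,8'-dimethoxy-1,1'-bis(methoxymethoxy)-[2,2'-binaphthalen]-4-yl]naphthalene-2-carboxylate, via benzylic lithium species 15 (not isolated), via open-chain Michael adduct 16 (not isolated), via 3-methoxytetralone ester 17 (not isolated)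
Conditions: LiN(i-Pr)2 (2.2 equiv), THF, −78 °C, 30 min; 14 (2.0 equiv), −78 °C to rt; aq NH4Cl
Reagents that add atoms: none
Why: Lithium diisopropylamide should remove a doubly benzylic proton of 13, acidified by both aryl rings and by the ortho ester (toluate-type extended enolate 15), in preference to ortho-metalation beside the acetals. The soft delocalised anion should add to the beta carbon of 14 (new C3–C4 bond) to give ester enolate 16, whose alpha carbon attacks the neighbouring benzoate carbonyl in a Dieckmann condensation (new C1–C2 bond, six-membered ring, 6-exo-trig closure) to give 17. The second equivalent of base keeps the acidic beta-keto ester from quenching unreacted 15; beta-elimination of the C3 methoxide and tautomerisation of the resulting naphthalenone then make the phenol ring of unit C aromatic, which drives the cascade. If methoxide leaves before ring closure, the gamma,gamma-diaryl enoate formed is deprotonated again at the same benzylic carbon and should converge on the same naphthoate. The closest known reaction type is the Staunton–Weinreb annulation (toluate-anion Michael–Dieckmann) in its aromatising variant with beta-alkoxy enoates. No stereocentre survives, since the centres of 16 and 17 are erased on aromatisation. The only selectivity needed is conjugate over carbonyl addition to 14; the pattern of the new ring (OH at C1 beside the C8 methoxy, unit B on C4) is dictated by the positions of the ester and the benzylic carbon in 13, and the doubly ortho-substituted benzoate resists intermolecular self-condensation.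

Step 11
Reactants: 18 methyl 1-hydroxy-8-methoxy-4-[8,8'-dimethoxy-1,1'-bis(methoxymethoxy)-[2,2'-binaphthalen]-4-yl]naphthalene-2-carboxylate
Product: 19 1-hydroxy-8-methoxy-4-[8,8'-dimethoxy-1,1'-bis(methoxymethoxy)-[2,2'-binaphthalen]-4-yl]naphthalene-2-carboxylic acid
Conditions: KOH (10 equiv), MeOH/THF/H2O (2:2:1), 65 °C; then 1 M HCl to pH 4, 0 °C
Reagents that add atoms: potassium hydroxide, [K+].[OH-]
Why: Saponification by acyl–oxygen cleavage; excess hydroxide and heat overcome deactivation by the naphtholate, and the MOM ethers are stable to base and to a brief cold acidification.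

Step 12
Reactants: 19 1-hydroxy-8-methoxy-4-[8,8'-dimethoxy-1,1'-bis(methoxymethoxy)-[2,2'-binaphthalen]-4-yl]naphthalene-2-carboxylic acid
Product: 20 8-methoxy-4-[8,8'-dimethoxy-1,1'-bis(methoxymethoxy)-[2,2'-binaphthalen]-4-yl]naphthalen-1-ol
Conditions: Cu2O (10 mol%), 1,10-phenanthroline (20 mol%), NMP/quinoline (3:1), 170 °C, argon
Reagents that add atoms: none
Why: Copper-catalysed protodecarboxylation of an ortho-hydroxy aromatic acid; a 1-hydroxy-2-naphthoic acid is predisposed to lose CO2 because its keto tautomer is a beta-keto acid, and the basic medium protects the MOM ethers.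

Step 13
Reactants: 20 8-methoxy-4-[8,8'-dimethoxy-1,1'-bis(methoxymethoxy)-[2,2'-binaphthalen]-4-yl]naphthalen-1-ol
Product: 21 5'',8,8'-trimethoxy-[2,2':4',1''-ternaphthalene]-1,1',4''-triol (target)
Conditions: 3 M aq HCl, MeOH/THF (1:1), 50 °C, degassed, argon
Reagents that add atoms: none
Why: Acid-catalysed acetal cleavage; methanol traps the methoxymethyl cation as dimethoxymethane so the free naphthols are not alkylated, and the aryl methyl ethers are inert to dilute acid.

## Compound list

1 | naphthalene-1,8-diol | Oc1cccc2cccc(O)c12 | starting material
2 | 8-methoxynaphthalen-1-ol | COc1cccc2cccc(O)c12 | intermediate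
3 | 8-methoxy-1-(methoxymethoxy)naphthalene | COCOc1cccc2cccc(OC)c12 | intermediate
4 | [8-methoxy-1-(methoxymethoxy)naphthalen-2-yl]lithium (not isolated) | [Li]c1ccc2cccc(OC)c2c1OCOC | intermediate
5 | 2-[8-methoxy-1-(methoxymethoxy)naphthalen-2-yl]-4,4,5,5-tetramethyl-1,3,2-dioxaborolane | COCOc1c(B2OC(C)(C)C(C)(C)O2)ccc2cccc(OC)c12 | intermediate
6 | 4-bromo-8-methoxynaphthalen-1-ol | COc1cccc2c(Br)ccc(O)c12 | intermediate
7 | 4-bromo-2-iodo-8-methoxynaphthalen-1-ol | COc1cccc2c(Br)cc(I)c(O)c12 | intermediate
8 | 4-bromo-2-iodo-8-methoxy-1-(methoxymethoxy)naphthalene | COc1cccc2c(Br)cc(I)c(OCOC)c12 | intermediate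
9 | 4-bromo-8,8'-dimethoxy-1,1'-bis(methoxymethoxy)-2,2'-binaphthalene | COc1cccc2c(Br)cc(-c3ccc4cccc(OC)c4c3OCOC)c(OCOC)c12 | intermediate
10 | methyl 2-methoxy-6-methylbenzoate | COc1cccc(C)c1C(=O)OC | starting material
11 | methyl 2-(bromomethyl)-6-methoxybenzoate | COc1cccc(CBr)c1C(=O)OC | intermediate
12 | [3-methoxy-2-(methoxycarbonyl)benzyl]zinc bromide (not isolated) | COc1cccc(C[Zn]Br)c1C(=O)OC | intermediate
13 | methyl 2-{[8,8'-dimethoxy-1,1'-bis(methoxymethoxy)-[2,2'-binaphthalen]-4-yl]methyl}-6-methoxybenzoate | COC(=O)c1c(OC)cccc1Cc1cc(-c2ccc3cccc(OC)c3c2OCOC)c(OCOC)c2c(OC)cccc12 | intermediate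
14 | methyl (E)-3-methoxyacrylate | CO/C=C/C(=O)OC | starting material
15 | benzylic lithium derivative of 13, a delocalised anion drawn with lithium on the benzylic carbon (not isolated) | COC(=O)c1c(OC)cccc1C([Li])c1cc(-c2ccc3cccc(OC)c3c2OCOC)c(OCOC)c2c(OC)cccc12 | intermediate
16 | lithium enolate of methyl 4-[8,8'-dimethoxy-1,1'-bis(methoxymethoxy)-[2,2'-binaphthalen]-4-yl]-3-methoxy-4-[3-methoxy-2-(methoxycarbonyl)phenyl]butanoate, mixture of diastereomers (not isolated) | COC(=O)c1c(OC)cccc1C(C(OC)C=C(OC)O[Li])c1cc(-c2ccc3cccc(OC)c3c2OCOC)c(OCOC)c2c(OC)cccc12 | intermediate
17 | methyl 4-[8,8'-dimethoxy-1,1'-bis(methoxymethoxy)-[2,2'-binaphthalen]-4-yl]-3,8-dimethoxy-1-oxo-1,2,3,4-tetrahydronaphthalene-2-carboxylate, mixture of diastereomers (not isolated) | COC(=O)C1C(OC)C(c2cc(-c3ccc4cccc(OC)c4c3OCOC)c(OCOC)c3c(OC)cccc23)c2cccc(OC)c2C1=O | intermediate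
18 | methyl 1-hydroxy-8-methoxy-4-[8,8'-dimethoxy-1,1'-bis(methoxymethoxy)-[2,2'-binaphthalen]-4-yl]naphthalene-2-carboxylate | COC(=O)c1cc(-c2cc(-c3ccc4cccc(OC)c4c3OCOC)c(OCOC)c3c(OC)cccc23)c2cccc(OC)c2c1O | intermediate
19 | 1-hydroxy-8-methoxy-4-[8,8'-dimethoxy-1,1'-bis(methoxymethoxy)-[2,2'-binaphthalen]-4-yl]naphthalene-2-carboxylic acid | OC(=O)c1cc(-c2cc(-c3ccc4cccc(OC)c4c3OCOC)c(OCOC)c3c(OC)cccc23)c2cccc(OC)c2c1O | intermediate
20 | 8-methoxy-4-[8,8'-dimethoxy-1,1'-bis(methoxymethoxy)-[2,2'-binaphthalen]-4-yl]naphthalen-1-ol | COc1cccc2c(-c3cc(-c4ccc5cccc(OC)c5c4OCOC)c(OCOC)c4c(OC)cccc34)ccc(O)c12 | intermediate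
21 | 5'',8,8'-trimethoxy-[2,2':4',1''-ternaphthalene]-1,1',4''-triol | COc1cccc2ccc(-c3cc(-c4ccc(O)c5c(OC)cccc45)c4cccc(OC)c4c3O)c(O)c12 | target

## Step count and least certain steps

Total: 13 steps. Longest linear sequence: 10 steps (1 → 2 → 6 → 7 → 8 → 9 → 13 → 18 → 19 → 20 → 21, that is steps 1, 4, 5, 6, 7, 9, 10, 11, 12 and 13).

Step 10 (key step). The most likely failure is slow conjugate addition of the crowded diarylmethyl anion to an acceptor that is deactivated by its beta-methoxy donor. Anionic oligomerisation of 14, proton return to the anion, or incomplete closure onto the doubly ortho-substituted benzoate could then dominate. The fallback sets out from 13 and comes back at 18. Compound 13 would be deprotonated as before and treated with methyl acrylate, a far more electrophilic acceptor. Michael addition and Dieckmann closure should then stop at methyl 4-[8,8'-dimethoxy-1,1'-bis(methoxymethoxy)-[2,2'-binaphthalen]-4-yl]-8-methoxy-1-oxo-1,2,3,4-tetrahydronaphthalene-2-carboxylate F1. Dehydrogenation of this largely enolic beta-keto ester with DDQ in 1,4-dioxane at 80 °C, with the doubly benzylic C4–H as hydride donor, should give 18. The oxidation level is thus adjusted after ring formation and not carried by the acceptor.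

Step 7. Halogen discrimination may be lost, with insertion into the C–Br bond of 8 or of 9 and over-arylation, and the hindered electron-rich boronate may protodeboronate during a slow transmetalation. The fallback sets out from 3 and 5 and comes back at 9; it brings the halogen in only after the biaryl bond exists.
- Compound 3 is lithiated as in step 3 (via 4) and quenched with 1,2-dibromotetrachloroethane to give 2-bromo-8-methoxy-1-(methoxymethoxy)naphthalene F2.
- HCl in MeOH frees 2-bromo-8-methoxynaphthalen-1-ol F3.
- Suzuki–Miyaura coupling of F3 with 5 (Pd(OAc)2, SPhos, K3PO4, toluene/H2O, 80 °C) should give 8,8'-dimethoxy-1'-(methoxymethoxy)-[2,2'-binaphthalen]-1-ol F4.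
- NBS in MeCN should brominate only the ring of the free naphthol at its single open para position, giving 4-bromo-8,8'-dimethoxy-1'-(methoxymethoxy)-[2,2'-binaphthalen]-1-ol F5.
- NaH and MOMCl then give 9.

Step 4. Ortho-bromination, double bromination or oxidation of the naphthol towards quinone-type material may compete with para-bromination. The fallback sets out from 3 and comes back at 7; it reverses the order of the halogens so that each position is dictated. Lithiation of 3 (via 4) and quenching with iodine gives 2-iodo-8-methoxy-1-(methoxymethoxy)naphthalene F6. HCl in MeOH gives 2-iodo-8-methoxynaphthalen-1-ol F7. NBS in MeCN, with the para position now the only open activated site, should give 7.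

Step 9. Zinc insertion may be accompanied by Wurtz-type homocoupling, 11 or 12 may lactonise to the phthalide on warming, and slow insertion of palladium into the hindered electron-rich C–Br bond may end in hydrodebromination. The fallback sets out from 9 and 11 and comes back at 13; it reverses the polarity of the coupling. Miyaura borylation of 9 (B2pin2, PdCl2(dppf), KOAc, 1,4-dioxane, 90 °C) gives 2-[8,8'-dimethoxy-1,1'-bis(methoxymethoxy)-[2,2'-binaphthalen]-4-yl]-4,4,5,5-tetramethyl-1,3,2-dioxaborolane F8. An sp2–sp3 Suzuki–Miyaura coupling of F8 with benzylic bromide 11 (Pd(PPh3)4, K2CO3, THF/H2O, 60 °C) should then give 13.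

Step 12. Protodecarboxylation of the hydrogen-bonded hydroxy acid may stay incomplete, or the MOM ethers and the electron-rich skeleton may degrade at 170 °C. The fallback sets out from 13 and comes back at 20; it moves the loss of CO2 to the beta-keto ester stage, where it is easy. The tetralone ester F1 is made from 13 as in the fallback to step 10. Krapcho dealkoxycarbonylation of F1 (LiCl, wet DMSO, 150 °C) gives 4-[8,8'-dimethoxy-1,1'-bis(methoxymethoxy)-[2,2'-binaphthalen]-4-yl]-8-methoxy-3,4-dihydronaphthalen-1(2H)-one F9. Dehydrogenation of F9 with DDQ in 1,4-dioxane at 80 °C should give 20, so steps 11 and 12 are bypassed.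

## Further compounds

F1 | step 10 | methyl 4-[8,8'-dimethoxy-1,1'-bis(methoxymethoxy)-[2,2'-binaphthalen]-4-yl]-8-methoxy-1-oxo-1,2,3,4-tetrahydronaphthalene-2-carboxylate (mixture of diastereomers) | COC(=O)C1CC(c2cc(-c3ccc4cccc(OC)c4c3OCOC)c(OCOC)c3c(OC)cccc23)c2cccc(OC)c2C1=O
F2 | step 7 | 2-bromo-8-methoxy-1-(methoxymethoxy)naphthalene | COCOc1c(Br)ccc2cccc(OC)c12
F3 | step 7 | 2-bromo-8-methoxynaphthalen-1-ol | COc1cccc2ccc(Br)c(O)c12
F4 | step 7 | 8,8'-dimethoxy-1'-(methoxymethoxy)-[2,2'-binaphthalen]-1-ol | COc1cccc2ccc(-c3ccc4cccc(OC)c4c3OCOC)c(O)c12
F5 | step 7 | 4-bromo-8,8'-dimethoxy-1'-(methoxymethoxy)-[2,2'-binaphthalen]-1-ol | COc1cccc2c(Br)cc(-c3ccc4cccc(OC)c4c3OCOC)c(O)c12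
F6 | step 4 | 2-iodo-8-methoxy-1-(methoxymethoxy)naphthalene | COCOc1c(I)ccc2cccc(OC)c12
F7 | step 4 | 2-iodo-8-methoxynaphthalen-1-ol | COc1cccc2ccc(I)c(O)c12
F8 | step 9 | 2-[8,8'-dimethoxy-1,1'-bis(methoxymethoxy)-[2,2'-binaphthalen]-4-yl]-4,4,5,5-tetramethyl-1,3,2-dioxaborolane | COCOc1c(-c2ccc3cccc(OC)c3c2OCOC)cc(B2OC(C)(C)C(C)(C)O2)c2cccc(OC)c12
F9 | step 12 | 4-[8,8'-dimethoxy-1,1'-bis(methoxymethoxy)-[2,2'-binaphthalen]-4-yl]-8-methoxy-3,4-dihydronaphthalen-1(2H)-one (racemic) | COc1cccc2c1C(=O)CCC2c1cc(-c2ccc3cccc(OC)c3c2OCOC)c(OCOC)c2c(OC)cccc12
A1 | alternative 1 | diisopropylsilylene-bridged trimer (seven-membered dioxasilepine across units A and B, unit C as MOM ether) | COc1cccc2ccc3-c4cc(-c5ccc(OCOC)c6c(OC)cccc56)c5cccc(OC)c5c4O[Si](C(C)C)(C(C)C)Oc3c12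
A2 | alternative 1 | (2-bromo-8-methoxynaphthalen-1-yloxy){8-methoxy-4-[5-methoxy-4-(methoxymethoxy)naphthalen-1-yl]naphthalen-1-yloxy}diisopropylsilane | COc1cccc2ccc(Br)c(O[Si](C(C)C)(C(C)C)Oc3ccc(-c4ccc(OCOC)c5c(OC)cccc45)c4cccc(OC)c34)c12
A3 | alternative 1 | 5,5'-dimethoxy-4'-(methoxymethoxy)-[1,1'-binaphthalen]-4-ol | COCOc1ccc(-c2ccc(O)c3c(OC)cccc23)c2cccc(OC)c12
A4 | alternative 1 | 5,5'-dimethoxy-[1,1'-binaphthalene]-4,4'-diol | COc1cccc2c(-c3ccc(O)c4c(OC)cccc34)ccc(O)c12
A5 | alternative 2 | trimer with free hydroxyl on unit A and MOM ethers on units B and C | COc1cccc2ccc(-c3cc(-c4ccc(OCOC)c5c(OC)cccc45)c4cccc(OC)c4c3OCOC)c(O)c12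
A6 | alternative 2 | 8-methoxy-1H-isochromen-1-one (8-methoxyisocoumarin) | COc1cccc2ccoc(=O)c12
A7 | alternative 2 | ({8-methoxy-1-(methoxymethoxy)-4-[5-methoxy-4-(methoxymethoxy)naphthalen-1-yl]naphthalen-2-yl}methyl)magnesium chloride | Cl[Mg]Cc1cc(-c2ccc(OCOC)c3c(OC)cccc23)c2cccc(OC)c2c1OCOC
A8 | alternative 3 | 5-bromo-8-methoxy-2-aryl-1-naphthyl acetate with benzyl ethers on units B and C | CC(=O)Oc1c(-c2cc(-c3ccc(OCc4ccccc4)c4c(OC)cccc34)c3cccc(OC)c3c2OCc2ccccc2)ccc2c(Br)ccc(OC)c12
A9 | alternative 3 | (E)-2-{1-(benzyloxy)-4-[4-(benzyloxy)-5-methoxynaphthalen-1-yl]-8-methoxynaphthalen-2-yl}-4-(2-bromo-5-methoxyphenyl)but-3-enoic acid (racemic) | OC(=O)C(/C=C/c1cc(OC)ccc1Br)c1cc(-c2ccc(OCc3ccccc3)c3c(OC)cccc23)c2cccc(OC)c2c1OCc1ccccc1
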